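## Retrosynthetic overview
1. The target comes from its tetramethyl ether; global O‑demethylation is the last step.
2. The pyranone ring is the only ring built and is formed last, by oxidative cyclisation of a 2'‑hydroxychalcone.
3. Key C–C disconnection: the chalcone Cα=Cβ bond, made by a crossed aldol (Claisen–Schmidt) condensation of 3‑(2,3‑dimethoxybenzyl)‑2‑hydroxy‑4,6‑dimethoxyacetophenone with benzaldehyde.
4. The acetophenone comes from ortho‑acylation of 2‑(2,3‑dimethoxybenzyl)‑3,5‑dimethoxyphenol. Its single free OH sits next to the benzyl‑bearing carbon, which fixes C8 rather than C6.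
5. The diarylmethane comes from 2,3‑dimethoxyphenyllithium and O‑benzyl‑4,6‑dimethoxysalicylaldehyde (from symmetric 2,4,6‑trimethoxybenzaldehyde), followed by deoxygenation. All three benzene rings are bought.

Assumption: the SMILES holds no stereocentre and no stereogenic double bond, so the target is achiral and needs no enantiocontrol. The racemic centres in 6, 13 and 15 are erased within the route.

## Route

**Step 1**
Reactants: 1 2,4,6‑trimethoxybenzaldehyde
Product: 2 2‑hydroxy‑4,6‑dimethoxybenzaldehyde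
Conditions: BCl3 (1.1 equiv), CH2Cl2, −78 → 0 °C; then H2O
Reagents that add atoms: none
Why: Chelation‑directed ether cleavage, in which BCl3 bound to the aldehyde oxygen cleaves only an ortho methoxy group through a six‑membered chelate, and the two ortho groups are equivalent so a single phenol forms.

**Step 2**
Reactants: 2 2‑hydroxy‑4,6‑dimethoxybenzaldehyde
Product: 3 2‑(benzyloxy)‑4,6‑dimethoxybenzaldehyde
Conditions: BnBr (1.2 equiv), K2CO3, DMF, 60 °C
Reagents that add atoms: benzyl bromide BrCc1ccccc1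
Why: Williamson ether synthesis masks the acidic phenol so that the aryllithium in step 3 is spent only on the aldehyde.

**Step 3**
Reactants: 3 2‑(benzyloxy)‑4,6‑dimethoxybenzaldehyde; 4 1,2‑dimethoxybenzene (veratrole)
Product: 6 [2‑(benzyloxy)‑4,6‑dimethoxyphenyl](2,3‑dimethoxyphenyl)methanol (racemic), via 2,3‑dimethoxyphenyllithium 5 (not isolated)
Conditions: 4 (1.3 equiv), n‑BuLi, TMEDA, THF, 0 °C → rt, 2 h; then 3, −78 → 0 °C; H2O quench
Reagents that add atoms: none
Why: Directed ortho‑metalation of veratrole occurs only next to a methoxy group, and 1,2‑addition of the aryllithium to the aldehyde gives a carbinol whose racemic stereocentre is removed in step 4.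

**Step 4**
Reactants: 6 [2‑(benzyloxy)‑4,6‑dimethoxyphenyl](2,3‑dimethoxyphenyl)methanol
Product: 7 1‑(benzyloxy)‑2‑(2,3‑dimethoxybenzyl)‑3,5‑dimethoxybenzene
Conditions: Et3SiH (3 equiv), TFA (4 equiv), CH2Cl2, 0 °C, 30 min
Reagents that add atoms: none
Why: Ionic hydrogenation (Kursanov–Parnes) works because the trialkoxy‑stabilised diarylmethyl cation forms readily in TFA and excess silane captures it irreversibly before Friedel–Crafts side reactions occur.

**Step 5**
Reactants: 7 1‑(benzyloxy)‑2‑(2,3‑dimethoxybenzyl)‑3,5‑dimethoxybenzene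
Product: 8 2‑(2,3‑dimethoxybenzyl)‑3,5‑dimethoxyphenol
Conditions: H2 (1 atm), 10 % Pd/C, EtOAc/EtOH, rt
Reagents that add atoms: none
Why: Catalytic hydrogenolysis cleaves only the benzylic C–O bond, while the methyl ethers and the diarylmethane C–C bonds are inert.

**Step 6**
Reactants: 8 2‑(2,3‑dimethoxybenzyl)‑3,5‑dimethoxyphenol
Product: 11 1‑[3‑(2,3‑dimethoxybenzyl)‑2‑hydroxy‑4,6‑dimethoxyphenyl]ethan‑1‑one, via aryl acetate 9 (not isolated), via difluoroboron chelate 10 (not isolated)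
Conditions: Ac2O (1.2 equiv), BF3·OEt2 (3 equiv), 65 °C, 2 h; then H2O/MeOH, 50 °C
Reagents that add atoms: acetic anhydride CC(=O)OC(C)=O
Why: O‑acetylation followed by a BF3‑mediated Fries rearrangement funnels the acyl group to the only free position ortho to the OH, because the six‑membered BF2 chelate is the thermodynamic sink and the phloroglucinol ring far outpaces the veratrole ring.

**Step 7 (key step)**
Reactants: 11 1‑[3‑(2,3‑dimethoxybenzyl)‑2‑hydroxy‑4,6‑dimethoxyphenyl]ethan‑1‑one; 12 benzaldehyde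
Product: 14 (E)‑1‑[3‑(2,3‑dimethoxybenzyl)‑2‑hydroxy‑4,6‑dimethoxyphenyl]‑3‑phenylprop‑2‑en‑1‑one, via aldol adduct 13 (not isolated)
Conditions: 12 (1.3 equiv), 50 % aq KOH (10 equiv), EtOH, rt, 24–48 h; then 1 M HCl to pH 3
Reagents that add atoms: none
Why: In this Claisen–Schmidt crossed aldol condensation the methyl ketone is the only enolisable partner and benzaldehyde the only good electrophile, and E1cB loss of water from the racemic aldol adduct gives the conjugated E‑enone.

**Step 8**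
Reactants: 14 (E)‑chalcone
Product: 16 8‑(2,3‑dimethoxybenzyl)‑5,7‑dimethoxy‑2‑phenyl‑4H‑chromen‑4‑one, via flavanone 15 (not isolated)
Conditions: I2 (10 mol %), DMSO, 120 °C, 2–3 h; aq Na2S2O3 wash
Reagents that add atoms: none
Why: Intramolecular oxa‑Michael closure through the only free OH followed by iodine‑catalysed dehydrogenation (α‑iodination and loss of HI, with DMSO reoxidising HI) gives the flavone, so the benzyl group must end up at C8.

**Step 9**
Reactants: 16 8‑(2,3‑dimethoxybenzyl)‑5,7‑dimethoxy‑2‑phenyl‑4H‑chromen‑4‑one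
Product: 17 8‑(2,3‑dihydroxybenzyl)‑5,7‑dihydroxy‑2‑phenyl‑4H‑chromen‑4‑one (target)
Conditions: BBr3 (10 equiv), CH2Cl2, −78 °C → rt → 40 °C, 24 h; ice/H2O; work‑up under N2
Reagents that add atoms: none
Why: Lewis‑acid ether cleavage with excess BBr3 removes all four aryl methyl ethers under anhydrous, non‑protic conditions that avoid ring opening of the pyranone (Wessely–Moser isomerisation to the 6‑benzyl isomer).

## Compound list
1 | 2,4,6‑trimethoxybenzaldehyde | COc1cc(OC)c(C=O)c(OC)c1 | starting material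
2 | 2‑hydroxy‑4,6‑dimethoxybenzaldehyde | COc1cc(O)c(C=O)c(OC)c1 | intermediate
3 | 2‑(benzyloxy)‑4,6‑dimethoxybenzaldehyde | COc1cc(OC)c(C=O)c(OCc2ccccc2)c1 | intermediate
4 | 1,2‑dimethoxybenzene (veratrole) | COc1ccccc1OC | starting material
5 | 2,3‑dimethoxyphenyllithium | [Li]c1cccc(OC)c1OC | intermediate
6 | [2‑(benzyloxy)‑4,6‑dimethoxyphenyl](2,3‑dimethoxyphenyl)methanol (racemic) | COc1cc(OC)c(C(O)c2cccc(OC)c2OC)c(OCc2ccccc2)c1 | intermediate
7 | 1‑(benzyloxy)‑2‑(2,3‑dimethoxybenzyl)‑3,5‑dimethoxybenzene | COc1cc(OC)c(Cc2cccc(OC)c2OC)c(OCc2ccccc2)c1 | intermediate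
8 | 2‑(2,3‑dimethoxybenzyl)‑3,5‑dimethoxyphenol | COc1cc(O)c(Cc2cccc(OC)c2OC)c(OC)c1 | intermediate
9 | 2‑(2,3‑dimethoxybenzyl)‑3,5‑dimethoxyphenyl acetate | COc1cc(OC(C)=O)c(Cc2cccc(OC)c2OC)c(OC)c1 | intermediate
10 | difluoroboron chelate of 11 | CC1=[O+][B-](F)(F)Oc2c(Cc3cccc(OC)c3OC)c(OC)cc(OC)c21 | intermediate
11 | 1‑[3‑(2,3‑dimethoxybenzyl)‑2‑hydroxy‑4,6‑dimethoxyphenyl]ethan‑1‑one | COc1cc(OC)c(C(C)=O)c(O)c1Cc1cccc(OC)c1OC | intermediate
12 | benzaldehyde | O=Cc1ccccc1 | starting material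
13 | 1‑[3‑(2,3‑dimethoxybenzyl)‑2‑hydroxy‑4,6‑dimethoxyphenyl]‑3‑hydroxy‑3‑phenylpropan‑1‑one (racemic) | COc1cc(OC)c(C(=O)CC(O)c2ccccc2)c(O)c1Cc1cccc(OC)c1OC | intermediate
14 | (E)‑1‑[3‑(2,3‑dimethoxybenzyl)‑2‑hydroxy‑4,6‑dimethoxyphenyl]‑3‑phenylprop‑2‑en‑1‑one | COc1cc(OC)c(C(=O)/C=C/c2ccccc2)c(O)c1Cc1cccc(OC)c1OC | intermediate
15 | 8‑(2,3‑dimethoxybenzyl)‑5,7‑dimethoxy‑2‑phenylchroman‑4‑one (racemic) | COc1cc(OC)c2C(=O)CC(c3ccccc3)Oc2c1Cc1cccc(OC)c1OC | intermediate
16 | 8‑(2,3‑dimethoxybenzyl)‑5,7‑dimethoxy‑2‑phenyl‑4H‑chromen‑4‑one | COc1cc(OC)c2c(=O)cc(-c3ccccc3)oc2c1Cc1cccc(OC)c1OC | intermediate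
17 | 8‑(2,3‑dihydroxybenzyl)‑5,7‑dihydroxy‑2‑phenyl‑4H‑chromen‑4‑one | O=c1cc(-c2ccccc2)oc2c(Cc3cccc(O)c3O)c(O)cc(O)c12 | target

## Summary
Total step count: 9. Longest linear sequence: 9 steps (1 → 17). Compounds 4 and 12 enter as purchased.

## Three steps most likely to fail

**Step 6.**
- Risk: some acyl group may enter the position para to the OH, and warm BF3 may scramble the acid‑labile diarylmethane. The para isomer has no OH next to the ketone, so it cannot give a flavone, and it is removed as a non‑chelated, base‑soluble phenol.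
- Fallback: it sets out from 8, uses no strong acid, and comes back to the route at 11.
  - MgCl2/Et3N/paraformaldehyde in MeCN at reflux (Casnati–Skattebøl formylation) reacts only ortho to the magnesium phenoxide. It gives 3‑(2,3‑dimethoxybenzyl)‑2‑hydroxy‑4,6‑dimethoxybenzaldehyde F1.
  - MeMgBr (2.5 equiv, THF, 0 °C) gives racemic 2‑(2,3‑dimethoxybenzyl)‑6‑(1‑hydroxyethyl)‑3,5‑dimethoxyphenol F2.
  - Activated MnO2 in CH2Cl2 oxidises the benzylic alcohol to 11.

**Step 8.**
- Risk: iodination of C6, oxidation of the doubly benzylic CH2, or partial loss of the 5‑O‑methyl group.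
- Fallback: it sets out from 11, needs no oxidant, and comes back to the route at 16.
  - LiHMDS (3.5 equiv, THF, −78 °C) forms the dianion, and benzoyl chloride (1.0 equiv) C‑acylates it in an intermolecular Claisen‑type condensation. The product is 1‑[3‑(2,3‑dimethoxybenzyl)‑2‑hydroxy‑4,6‑dimethoxyphenyl]‑3‑phenylpropane‑1,3‑dione F3.
  - Cyclodehydration in AcOH with catalytic H2SO4 at 95 °C closes the pyranone. The 5‑oxygen is still methylated, so no isomerisation is possible.

**Step 9.**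
- Risk: the 7‑methyl ether, whose oxygen is conjugated with the C4 carbonyl (a vinylogous ester), may survive. Forcing the reaction invites isomerisation and loss of the air‑sensitive catechol.
- Fallback: it sets out from 16, splits the deprotection into two mechanistically different stages, and comes back to the route at 17.
  - BBr3 (5 equiv, −78 → 0 °C) removes the chelated 5‑methyl and the two veratrole methyls. It gives 8‑(2,3‑dihydroxybenzyl)‑5‑hydroxy‑7‑methoxy‑2‑phenyl‑4H‑chromen‑4‑one F4, which is isolated.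
  - The last methyl group is removed by SN2 attack of a soft nucleophile with AlCl3/EtSH in CH2Cl2, 0 °C → rt (hard acid/soft nucleophile cleavage).

## Further compounds
F1 | step 6 | 3‑(2,3‑dimethoxybenzyl)‑2‑hydroxy‑4,6‑dimethoxybenzaldehyde | COc1cc(OC)c(C=O)c(O)c1Cc1cccc(OC)c1OC
F2 | step 6 | 2‑(2,3‑dimethoxybenzyl)‑6‑(1‑hydroxyethyl)‑3,5‑dimethoxyphenol (racemic) | COc1cc(OC)c(C(C)O)c(O)c1Cc1cccc(OC)c1OC
F3 | step 8 | 1‑[3‑(2,3‑dimethoxybenzyl)‑2‑hydroxy‑4,6‑dimethoxyphenyl]‑3‑phenylpropane‑1,3‑dione | COc1cc(OC)c(C(=O)CC(=O)c2ccccc2)c(O)c1Cc1cccc(OC)c1OC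
F4 | step 9 | 8‑(2,3‑dihydroxybenzyl)‑5‑hydroxy‑7‑methoxy‑2‑phenyl‑4H‑chromen‑4‑one | COc1cc(O)c2c(=O)cc(-c3ccccc3)oc2c1Cc1cccc(O)c1O
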